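**Retrosynthetic overview**
- The target is reached last by global O-demethylation of its hexa-O-methyl ether.
- Both ArC(=O)CH2CH2–Ar chains are cut at the CH2–aryl bond into a ketone homoenolate (a 1-arylcyclopropanol) plus an aryl halide. The two bonds are made in one flask on a biaryl that carries a cyclopropanol on ring C and a chloride on ring B: first with 4-bromoanisole (ring D), then with the ring A cyclopropanol.
- The biaryl cyclopropanol comes from its methyl ester (Kulinkovich), which comes from a Suzuki coupling of methyl 5-bromo-2,4-dimethoxybenzoate with (5-chloro-2-methoxyphenyl)boronic acid. The ring A cyclopropanol comes from methyl 2,4-dimethoxybenzoate.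
- Rings: all four benzene rings are bought (A = terminal resorcinol ketone, B = central phenol, C = central resorcinol, D = terminal phenol). The only rings built are two cyclopropanols (on ring C first, on ring A second), and both are opened again in the key step.

Assumption: the target has no stereocentre and its biaryl axis (only two ortho substituents) rotates freely, so it is achiral and there is no enantiomer to select.

**Step 1**
Reactants: 1 methyl 5-bromo-2,4-dimethoxybenzoate; 2 (5-chloro-2-methoxyphenyl)boronic acid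
Product: 3 methyl 5-(5-chloro-2-methoxyphenyl)-2,4-dimethoxybenzoate
Conditions: Pd(dppf)Cl2 (3 mol %), K3PO4, 1,4-dioxane/H2O (5:1), 85 °C
Reagents that add atoms: none
Why: Suzuki–Miyaura coupling; zerovalent palladium formed from Pd(dppf)Cl2 inserts into the C–Br bond of 1 far faster than into the electron-rich C–Cl bond, so the chloride survives as the later coupling handle.

**Step 2**
Reactants: 3 methyl 5-(5-chloro-2-methoxyphenyl)-2,4-dimethoxybenzoate
Product: 4 1-[5-(5-chloro-2-methoxyphenyl)-2,4-dimethoxyphenyl]cyclopropan-1-ol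
Conditions: EtMgBr (3 equiv, slow addition), Ti(OiPr)4 (0.3 equiv), THF, 0 °C to rt; then aqueous work-up
Reagents that add atoms: ethylmagnesium bromide, CC[Mg]Br
Why: Kulinkovich cyclopropanation; the titanacyclopropane made from Ti(OiPr)4 and two EtMgBr acts as a 1,2-dicarbanion that adds twice to the ester carbon, while the aryl chloride and methyl ethers are inert, and no stereocentre is formed.

**Step 3**
Reactants: 5 methyl 2,4-dimethoxybenzoate
Product: 6 1-(2,4-dimethoxyphenyl)cyclopropan-1-ol
Conditions: EtMgBr (3 equiv, slow addition), Ti(OiPr)4 (0.3 equiv), THF, 0 °C to rt; then aqueous work-up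
Reagents that add atoms: ethylmagnesium bromide, CC[Mg]Br
Why: Kulinkovich cyclopropanation of an aryl ester by the same titanacyclopropane mechanism as in step 2, giving the ring A homoenolate precursor.

**Step 4**
Reactants: 4 1-[5-(5-chloro-2-methoxyphenyl)-2,4-dimethoxyphenyl]cyclopropan-1-ol; 7 4-bromoanisole; 6 1-(2,4-dimethoxyphenyl)cyclopropan-1-ol
Product: 9 1-[5-{5-[3-(2,4-dimethoxyphenyl)-3-oxopropyl]-2-methoxyphenyl}-2,4-dimethoxyphenyl]-3-(4-methoxyphenyl)propan-1-one (the hexa-O-methyl ether of the target), via aryl chloride ketone 8 (not isolated)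
Conditions: a) 7 (1.0 equiv), Pd(OAc)2 (5 mol %), dppb (6 mol %), Cs2CO3 (3 equiv), toluene, 80 °C; b) then 6 (1.3 equiv), Pd(OAc)2 (5 mol %), XPhos (12 mol %), 110 °C, same flask
Reagents that add atoms: none
Why: Proposed new method: each cyclopropanol serves as a ketone homoenolate, because its arylpalladium alkoxide undergoes strain-driven β-carbon elimination to an aryl(β-ketoalkyl)palladium species that reductively eliminates the CH2–aryl bond; the dppb catalyst inserts only into the C–Br bond of 7, so 4 reacts at its cyclopropanol and keeps its C–Cl bond, and the XPhos catalyst added afterwards activates that C–Cl bond of 8 for the homoenolate from 6; the closest known reaction type is the palladium-catalysed ring-opening cross-coupling of cyclopropanols with aryl bromides, combined with bromide-before-chloride sequential cross-coupling.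

**Step 5**
Reactants: 9 1-[5-{5-[3-(2,4-dimethoxyphenyl)-3-oxopropyl]-2-methoxyphenyl}-2,4-dimethoxyphenyl]-3-(4-methoxyphenyl)propan-1-one
Product: 10 1-[5-{5-[3-(2,4-dihydroxyphenyl)-3-oxopropyl]-2-hydroxyphenyl}-2,4-dihydroxyphenyl]-3-(4-hydroxyphenyl)propan-1-one (CID44566750)
Conditions: BBr3 (10 equiv), CH2Cl2, −78 °C to rt; then ice/H2O
Reagents that add atoms: none
Why: Lewis-acid aryl methyl ether cleavage; BBr3 binds each methoxy oxygen and bromide removes the methyl group by SN2 (the two methoxy groups ortho to the carbonyls go first by chelation), the saturated ketone chains are untouched, and there is no stereocentre to scramble.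

**Compound list**
1 | methyl 5-bromo-2,4-dimethoxybenzoate | COC(=O)c1cc(Br)c(OC)cc1OC | starting material
2 | (5-chloro-2-methoxyphenyl)boronic acid | COc1ccc(Cl)cc1B(O)O | starting material
3 | methyl 5-(5-chloro-2-methoxyphenyl)-2,4-dimethoxybenzoate | COC(=O)c1cc(-c2cc(Cl)ccc2OC)c(OC)cc1OC | intermediate
4 | 1-[5-(5-chloro-2-methoxyphenyl)-2,4-dimethoxyphenyl]cyclopropan-1-ol | OC1(CC1)c1cc(-c2cc(Cl)ccc2OC)c(OC)cc1OC | intermediate
5 | methyl 2,4-dimethoxybenzoate | COC(=O)c1ccc(OC)cc1OC | starting material
6 | 1-(2,4-dimethoxyphenyl)cyclopropan-1-ol | OC1(CC1)c1ccc(OC)cc1OC | intermediate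
7 | 4-bromoanisole | COc1ccc(Br)cc1 | starting material
8 | 1-[5-(5-chloro-2-methoxyphenyl)-2,4-dimethoxyphenyl]-3-(4-methoxyphenyl)propan-1-one | O=C(CCc1ccc(OC)cc1)c1cc(-c2cc(Cl)ccc2OC)c(OC)cc1OC | intermediate
9 | 1-[5-{5-[3-(2,4-dimethoxyphenyl)-3-oxopropyl]-2-methoxyphenyl}-2,4-dimethoxyphenyl]-3-(4-methoxyphenyl)propan-1-one | O=C(CCc1ccc(OC)cc1)c1cc(-c2cc(CCC(=O)c3ccc(OC)cc3OC)ccc2OC)c(OC)cc1OC | intermediate
10 | 1-[5-{5-[3-(2,4-dihydroxyphenyl)-3-oxopropyl]-2-hydroxyphenyl}-2,4-dihydroxyphenyl]-3-(4-hydroxyphenyl)propan-1-one | O=C(CCc1ccc(O)c(-c2cc(C(=O)CCc3ccc(O)cc3)c(O)cc2O)c1)c1ccc(O)cc1O | target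

**Totals**
Total step count: 5. Longest linear sequence: 4 (steps 1, 2, 4, 5); step 3 is a one-step side branch.

**Steps most likely to fail, with fallbacks**

Step 4 (one-flask double homoenolate arylation). The weak point is the second stage, where an electron-rich aryl chloride must enter the cyclopropanol coupling. Oligomerisation of 4, β-hydride elimination to enones and ketone α-arylation are further risks. The fallback sets out from 8 (made by running part a alone and isolating it) and from 6, and comes back at 9. Miyaura borylation of 8 (B2pin2, Pd2(dba)3, XPhos, KOAc, dioxane, 100 °C) gives the pinacol boronate 1-[2,4-dimethoxy-5-[2-methoxy-5-(4,4,5,5-tetramethyl-1,3,2-dioxaborolan-2-yl)phenyl]phenyl]-3-(4-methoxyphenyl)propan-1-one F1. Cyclopropanol 6 is opened oxidatively (Pd(OAc)2, pyridine, O2, toluene, 80 °C) to the aryl vinyl ketone 1-(2,4-dimethoxyphenyl)prop-2-en-1-one F2. Rhodium-catalysed conjugate addition of F1 to F2 ([Rh(cod)OH]2, dioxane/H2O, 50 °C) then gives 9.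

Step 2 (Kulinkovich reaction on the electron-rich biaryl ester). The deactivated, ortho-methoxy ester may react sluggishly or give ethyl ketone and carbinol by-products. The fallback sets out from 2 and comes back at 4, making the cyclopropanol by aryl addition to a cyclopropanone equivalent instead of building it on the ester. Mono-Suzuki coupling of 2 with excess 1,5-dibromo-2,4-dimethoxybenzene (3 equiv, Pd(dppf)Cl2, K3PO4, dioxane/H2O, 85 °C) gives 1-bromo-5-(5-chloro-2-methoxyphenyl)-2,4-dimethoxybenzene F3. Bromine–lithium exchange (n-BuLi, THF, −78 °C) gives [5-(5-chloro-2-methoxyphenyl)-2,4-dimethoxyphenyl]lithium F4. This is added to cyclopropanone released in situ from 1-ethoxycyclopropan-1-ol and MeMgBr (THF, 0 °C to rt) and gives 4.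

Step 5 (sixfold demethylation in one operation). Incomplete cleavage of the four non-chelated ethers or decomposition of the electron-rich polyphenol is possible. The fallback sets out from 9 and comes back at 10 in two mechanistically different stages. AlCl3 (CH2Cl2, 0 °C to rt) removes only the two methyl groups ortho to the carbonyls by chelation and gives 1-[2-hydroxy-5-{5-[3-(2-hydroxy-4-methoxyphenyl)-3-oxopropyl]-2-methoxyphenyl}-4-methoxyphenyl]-3-(4-methoxyphenyl)propan-1-one F5. The remaining four ethers are then cleaved by thiolate SN2 attack under basic conditions (NaSEt, DMF, 130 °C; acid work-up) to give 10.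

**Further compounds**
F1 | step 4 | 1-[2,4-dimethoxy-5-[2-methoxy-5-(4,4,5,5-tetramethyl-1,3,2-dioxaborolan-2-yl)phenyl]phenyl]-3-(4-methoxyphenyl)propan-1-one | O=C(CCc1ccc(OC)cc1)c1cc(-c2cc(B3OC(C)(C)C(C)(C)O3)ccc2OC)c(OC)cc1OC
F2 | step 4 | 1-(2,4-dimethoxyphenyl)prop-2-en-1-one | C=CC(=O)c1ccc(OC)cc1OC
F3 | step 2 | 1-bromo-5-(5-chloro-2-methoxyphenyl)-2,4-dimethoxybenzene | COc1cc(OC)c(-c2cc(Cl)ccc2OC)cc1Br
F4 | step 2 | [5-(5-chloro-2-methoxyphenyl)-2,4-dimethoxyphenyl]lithium | [Li]c1cc(-c2cc(Cl)ccc2OC)c(OC)cc1OC
F5 | step 5 | 1-[2-hydroxy-5-{5-[3-(2-hydroxy-4-methoxyphenyl)-3-oxopropyl]-2-methoxyphenyl}-4-methoxyphenyl]-3-(4-methoxyphenyl)propan-1-one | O=C(CCc1ccc(OC)cc1)c1cc(-c2cc(CCC(=O)c3ccc(OC)cc3O)ccc2OC)c(OC)cc1O
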